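## Structural features

The target is a biflavanone: two 2-arylchroman-4-one units, each a phloroglucinol-type ring A fused to a dihydropyranone ring C that carries an aryl ring B at C2. The units are joined only by a diaryl ether oxygen between C3' of ring B of unit 1 (which also bears the 4'-hydroxyl) and C4' of ring B of unit 2. Unit 1 is the 5-hydroxy-7-methoxy flavanone and unit 2 the 5,7-dihydroxy flavanone, so one methyl ether is all that separates the two halves electronically. The two stereocentres, C2 of each unit (both S), are not adjacent: the diaryl ether and more than ten bonds lie between them, so neither can direct the other and each must be set by a reagent or catalyst. Both C2–O1 bonds are benzylic aryl ethers β to the C4 ketone. Base (or hot acid) enolises C3 and expels the ring A phenoxide, and re-closure racemises C2; the same bonds can also be hydrogenolysed, and the free phloroglucinol rings are oxidisable. The real difficulty is to install two remote C2 configurations and keep them, while one methylated oxygen is distinguished from five free ones on an unsymmetrical diaryl ether. The key step uses the fact that ring C of unit 1 is fused to ring A through O1–C8a and C4–C4a on neighbouring arene carbons next to the C5 oxygen. This is the ortho-difunctionalisation pattern that a 3-alkoxy aryne delivers to an oxygen nucleophile with a tethered acyl group.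

## Logic of the disconnections

28 to 27. The four phenolic O–CH2Ph bonds are cut (O5 and O4' of unit 1, O5 and O7 of unit 2). The free phenols and the two base-labile C2 centres tolerate only a neutral last step, and benzyl ethers leave the O7 methyl ether as the one permanent ether. The gain is that every earlier intermediate is a neutral ether. The forward step must stop before the benzylic C2–O1 bonds or the ketones are reduced.

27 to 22 and 26. The C2–C1' bond of unit 2 is cut. It joins a planar, achiral ring system to an aryl nucleophile, so the second stereocentre can be made by a chiral catalyst in a weakly acidic medium after unit 1 is complete. Unit 2 shrinks to 26 and the whole diaryl ether travels in 22. The forward step needs pure catalyst control, because C2 of unit 1 is too far away to help or hinder, and it must be free of base.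

22 to 21 to 20. The aryl C–B bond is traced back to C–Br. Bromine is inert to divalent copper, amide enolates, hydride transfer and the aryne step, and becomes the reactive site only when needed. The demand is a borylation whose base is too weak to enolise C3.

26 to 24 to 23. O1–C2 and C2–C3 of the pyranone are cut (C2 comes from a formamide acetal), then two O–benzyl bonds. This reaches a catalogue ketone; the forward benzylation must spare the hydroxyl that is hydrogen-bonded to the carbonyl.

20 to 8 and 15 (key disconnection). O1–C8a and C4–C4a are cut. These are two bonds on adjacent arene carbons, one to oxygen and one to an acyl carbon, which is the retron of an aryne. C2 is not touched, so its configuration can be set earlier by reduction of an open-chain ketone, and ring A arrives with its three oxygens already differentiated. 20 falls into two fragments of similar size, each three steps from catalogue compounds. The forward step demands oxygen attack at the aryne carbon remote from the benzyloxy group, acylation of the aryl carbanion faster than removal of a C3 proton, and a tetrahedral adduct that survives until the quench.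

15 to 11 to 10 to 9. The C–Si bond (with O–Tf), one O–benzyl bond and the C–I bond are cut. Silicon must sit between the triflate and benzyloxy oxygens; in 9 that carbon lies on the symmetry axis between the two hydroxyls, so a halogen placed there fixes the site before the oxygens are differentiated. The demands are iodination between the hydroxyls and a mono-alkylation of a symmetric diol.

8 to 7 to 3 and 4. The carbinol C–H bond is cut back to the aryl ketone, then the bond between the ketone carbon and the methylene. Aryl ketone reduction is the most dependable catalytic route to a benzylic carbinol, and the keto amide is a Claisen product of an ester and an acetamide. The demands are hydride delivery to the Re face and a single acylation.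

3 to 1 and 2. The diaryl ether C–O bond on the bromophenyl ring is cut. An oxidative copper coupling at room temperature forms it without touching C–Br. The demand is chemoselectivity for boron over bromine.

## Other disconnections considered

Alternative 1: The cut is made at both C8a–O1 bonds and leads to the open-chain bis(β-hydroxy ketone) A2, (S)-configured at both carbinols, with a fluorine ortho to each ketone. In the forward sense a carbonate base in a dipolar aprotic solvent would form both alkoxides, and two intramolecular addition–elimination substitutions at the fluorinated carbons would close both rings C to give A1, which is identical with 27.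
- In its favour: the reaction type is established, which the chosen key step is not, so on precedent of the bond-forming event this plan is the better one. The carbinol C–O bonds are not broken, so retention is expected in principle, as in the chosen plan (equal). A1 is one hydrogenolysis from the target, so the endgame is shorter than borylation, hydrolysis and conjugate addition (better).
- Against it: each fluorinated ring carries two alkoxy donors and a ketone twisted by two ortho substituents, so substitution would need heat. Under those conditions a β-hydroxy aryl ketone can dehydrate by E1cB or cleave by retro-aldol. Every flavanone ring that has closed then sits in carbonate base, the medium that opens it at C2–O1.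
- Comparison: both stereocentres are exposed here, whereas the chosen plan masks the unit 1 ketone as a hemiaminal until the quench and builds unit 2 without base. A2 also needs two enantioselective carbinol constructions on two different fluorinated aryl ketone fragments, so overall step economy is about equal.

Alternative 2: The cut removes two C–C bonds of ring B of unit 2 (C1'–C6' and C2'–C3') and gives the terminal alkyne A4 and the 2-aryloxy diene A5. In the forward sense a low-valent cobalt diphosphine catalyst (CoBr2(dppe) reduced by Zn, with ZnI2) would join them in a formal [4+2] cycloaddition to the 1,4-cyclohexadiene A6, which a quinone oxidant would aromatise in the same flask to A3.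
- In its favour: ring B is made with the ether oxygen already attached, so neither an oxidative C–O coupling nor arylboron chemistry on a flavanone is needed (better). C2 of unit 2 is present in A4 before the key step and is a spectator; A4 could come from 26 by catalytic asymmetric alkynylation. The cycloaddition is neutral and of a known catalytic type (better on precedent).
- Against it: para versus meta regiochemistry depends on the ligand. A5 is an acid-sensitive enol-ether diene that takes several steps to make and polymerises easily. The quinone oxidant is the classical reagent for dehydrogenating flavanones and also attacks benzyl ethers, so aromatisation competes with loss of the C2 centre.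
- Comparison: A3 is only half of the molecule. Its chloroarene must still be turned into the whole of unit 1, with a second stereocentre, next to a finished base-labile flavanone, which excludes alkoxide or enolate chemistry at that stage. Step economy is clearly worse.

Alternative 3: The cut removes three C–C bonds of ring A of unit 1 (C5–C6, C7–C8 and C4a–C5) and leads to the diazo ketone A8, a 2-aryl-2,3-dihydropyran-4-one with a diazoacetyl group at C6, and methoxyethyne A9. In the forward sense irradiation would trigger a Wolff rearrangement, and [2+2] cycloaddition with A9, four-electron ring opening, six-electron ring closure and tautomerisation would give A7.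
- In its favour: the pericyclic cascade is known chemistry (better on precedent). The polarity of the alkynyl ether places hydroxyl and methoxy in the 5,7-pattern and leaves the C5 hydroxyl free, so one protecting group and the question of aryne regiochemistry both disappear (better). The medium is neutral and C2 is a spectator (equal). C2 of A8 could be set by a catalytic asymmetric hetero-Diels–Alder reaction, which is as well founded as ketone reduction (equal).
- Against it: A8 is a vinylogous ester bearing a diazo ketone. Its preparation needs a C6 acyl group and a diazo transfer next to an enolisable dihydropyranone that is prone to ring opening, several steps more than 8 and 15 together. The enone chromophore competes for light, and A9 is volatile and unstable.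
- Comparison: after A7 the same four-step endgame as in the chosen plan still follows. The key step is probably more robust and the precursor synthesis less so; the route is longer by several steps.

Key step: step 7

Remark 1: compound 1 is taken as a catalogue compound (the 4-O-benzyl ether of a commercial catechol ester).

Remark 2: the connectivity of the key step was checked atom by atom and needs no correction: the triflate carbon of 15 becomes C8a and the silicon-bearing carbon C4a, which puts benzyloxy at C5 and methoxy at C7.

Remark 3: three design changes are made. Iodination between the hydroxyls replaces a bromination whose site selectivity on this ring cannot be defended. THF replaces nitrile solvents in the key step, so that no C–H acid can protonate the aryl carbanion. The alkoxide is formed with NaH, so that no conjugate acid remains.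

Remark 4: in step 12 the ligand antipode is assigned by transferring the facial model of cyclic enones to the chromone; this assignment is the least secure stereochemical argument in the route.

Remark 5: the counter-ion of 18 and 19 is written as sodium, although caesium is also present.

## Route

Step 1
Reactants: 1 methyl 4-(benzyloxy)-3-hydroxybenzoate; 2 4-bromophenylboronic acid
Product: 3 methyl 4-(benzyloxy)-3-(4-bromophenoxy)benzoate
Conditions: 2 (2 equiv), Cu(OAc)2 (1 equiv), pyridine, 4 Å MS, CH2Cl2, air, rt
Reagents that add atoms: none
Why: Chan–Lam oxidative C–O coupling: the phenoxide of 1 and the aryl group of 2 meet on copper, and reductive elimination from a trivalent copper aryl phenoxide gives the diaryl ether, air returning copper to the divalent state. No zerovalent palladium or strong base is present, so the C–Br bond, the ester and the benzyl ether are not touched.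

Step 2
Reactants: 3 methyl 4-(benzyloxy)-3-(4-bromophenoxy)benzoate; 4 N-methoxy-N-methylacetamide
Product: 7 3-[4-(benzyloxy)-3-(4-bromophenoxy)phenyl]-N-methoxy-N-methyl-3-oxopropanamide, via lithium amide enolate 5 (not isolated), via chelated lithium enolate 6 (not isolated)
Conditions: 4 (2.6 equiv), LiN(i-Pr)2 (2.5 equiv), THF, −78 °C; then 3, −78 → −20 °C; aq. NH4Cl
Reagents that add atoms: none
Why: Claisen-type acylation of enolate 5 by the aryl ester; the product is more acidic than 4 and is held as enolate 6 until the quench, which prevents a second addition and explains the excess of 5. The amide base is consumed by 4 before 3 is added, so the C–Br bond and the ring protons are left alone.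

Step 3
Reactants: 7 3-[4-(benzyloxy)-3-(4-bromophenoxy)phenyl]-N-methoxy-N-methyl-3-oxopropanamide
Product: 8 (S)-3-[4-(benzyloxy)-3-(4-bromophenoxy)phenyl]-3-hydroxy-N-methoxy-N-methylpropanamide
Conditions: RuCl[(S,S)-TsDPEN](p-cymene) (1 mol%), HCO2H/Et3N (5:2), EtOAc, 35 °C
Reagents that add atoms: none
Why: Noyori–Ikariya asymmetric transfer hydrogenation of an aryl ketone: the ruthenium hydride transfers hydride and proton in an outer-sphere six-membered transition state in which the aryl group is held by a CH–π contact with the cymene ligand. With the (S,S)-ligand hydride should reach the Re face and give the (S)-carbinol, the sense known for acetophenone-type ketones (aryl outranks CH2 in both). Formate as reductant leaves the C–Br bond, the benzyl ether and the N–O bond intact.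

Step 4
Reactants: 9 5-methoxyresorcinol
Product: 10 2-iodo-5-methoxybenzene-1,3-diol
Conditions: I2 (1.0 equiv), NaHCO3, THF/H2O, 0 °C
Reagents that add atoms: iodine, II
Why: Electrophilic iodination under aqueous hydrogen carbonate, the conditions under which resorcinol and its 5-alkyl homologues are iodinated at the carbon between the two hydroxyls. That carbon lies on the symmetry axis of 9, so the later silyl group is fixed between the oxygens that become the triflate and the benzyl ether.

Step 5
Reactants: 10 2-iodo-5-methoxybenzene-1,3-diol
Product: 11 3-(benzyloxy)-2-iodo-5-methoxyphenol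
Conditions: BnBr (1.0 equiv), K2CO3 (1.0 equiv), acetone, 40 °C
Reagents that add atoms: benzyl bromide, BrCc1ccccc1
Why: Williamson mono-alkylation of a symmetric diol: the hydroxyls are equivalent, so only one mono-ether can form. The distribution is statistical; the bis-ether is removed by chromatography and unreacted 10 is recycled.

Step 6
Reactants: 11 3-(benzyloxy)-2-iodo-5-methoxyphenol
Product: 15 3-(benzyloxy)-5-methoxy-2-(trimethylsilyl)phenyl trifluoromethanesulfonate, via aryl trimethylsilyl ether 12 (not isolated), via aryllithium 13 (not isolated), via lithium phenoxide 14 (not isolated)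
Conditions: HMDS, THF, 65 °C, concentrate; n-BuLi, THF, −78 °C; Tf2O, −78 °C → rt
Reagents that add atoms: hexamethyldisilazane, C[Si](C)(C)N[Si](C)(C)C; trifluoromethanesulfonic anhydride, O=S(=O)(OS(=O)(=O)C(F)(F)F)C(F)(F)F
Why: Standard route to ortho-silylaryl triflates: O-silylation, iodine–lithium exchange (faster than benzylic deprotonation at −78 °C), 1,3 O→C silyl shift (retro-Brook) of 13 to 14, and O-triflation. Silicon ends on the carbon that bore iodine, between the triflate and the benzyloxy group.

Step 7
Reactants: 8 (S)-3-[4-(benzyloxy)-3-(4-bromophenoxy)phenyl]-3-hydroxy-N-methoxy-N-methylpropanamide; 15 3-(benzyloxy)-5-methoxy-2-(trimethylsilyl)phenyl trifluoromethanesulfonate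
Product: 20 (S)-5-(benzyloxy)-2-[4-(benzyloxy)-3-(4-bromophenoxy)phenyl]-7-methoxychroman-4-one, via sodium alkoxide 16 (not isolated), via aryne 17 (not isolated), via aryl carbanion 18 (not isolated), via hemiaminal alkoxide 19 (not isolated)
Conditions: 8, NaH (1.05 equiv), THF, 0 °C; then 15 (1.3 equiv), CsF (3 equiv), 18-crown-6, THF, 0 °C → rt; aq. NH4Cl, 0 °C
Reagents that add atoms: none
Why: Proposed new method: fluoride attack on silicon in 15 expels triflate and releases aryne 17; alkoxide 16 adds to the aryne carbon remote from the benzyloxy group, because the C–O dipole polarises the strained triple bond and stabilises the carbanion that develops on the neighbouring carbon (18). That carbanion lies in the arene plane and adds to the Weinreb carbonyl in a 6-exo-trig closure that completes ring C as hemiaminal alkoxide 19, which should release ketone 20 and N,O-dimethylhydroxylamine only on the buffered quench, so that the enolisable flavanone does not meet base. The closest known reaction type is the fluoride-mediated aryne annulation of ortho-hydroxyaryl esters to xanthones (O-arylation followed by intramolecular acyl substitution); an aliphatic β-alkoxy amide has not been used as the partner. No stereocentre is created: C2 is the carbinol carbon of 8, whose C–O bond is never broken, so the S configuration of step 3 is carried over provided that retro-aldol cleavage of 16 stays slow, hence NaH at 0 °C and immediate use. Regioselectivity (oxygen to C8a, acyl to C4a) rests on the 3-alkoxy substituent of 17; the 5-methoxy group is meta to the attacked carbon and exerts no opposing influence. Chemoselectivity requires carbonyl addition of 18 to outrun proton abstraction from C3, which would lead to β-elimination of the new aryl ether; the weakly acidic amide α-hydrogens, the short tether and the aprotic medium (alkoxide pre-formed with loss of H2, no alcohol or nitrile present) favour addition. Transient silylation of 16 by 15 is harmless because fluoride returns the alkoxide.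

Step 8
Reactants: 20 (S)-5-(benzyloxy)-2-[4-(benzyloxy)-3-(4-bromophenoxy)phenyl]-7-methoxychroman-4-one
Product: 21 (S)-5-(benzyloxy)-2-{4-(benzyloxy)-3-[4-(4,4,5,5-tetramethyl-1,3,2-dioxaborolan-2-yl)phenoxy]phenyl}-7-methoxychroman-4-one
Conditions: B2pin2, PdCl2(dppf) (3 mol%), KOAc, 1,4-dioxane, 80 °C
Reagents that add atoms: bis(pinacolato)diboron, CC1(C)OB(OC1(C)C)B1OC(C)(C)C(C)(C)O1
Why: Miyaura borylation: oxidative addition of C–Br to zerovalent palladium, acetate-assisted transmetalation with the diboron reagent and reductive elimination. KOAc in dry dioxane is the weakest base that sustains the cycle and is sparingly soluble, which should keep enolisation at C3 (the route to ring opening at C2) slow.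

Step 9
Reactants: 21 (S)-5-(benzyloxy)-2-{4-(benzyloxy)-3-[4-(4,4,5,5-tetramethyl-1,3,2-dioxaborolan-2-yl)phenoxy]phenyl}-7-methoxychroman-4-one
Product: 22 (S)-{4-[2-(benzyloxy)-5-(5-(benzyloxy)-7-methoxy-4-oxochroman-2-yl)phenoxy]phenyl}boronic acid
Conditions: NaIO4, NH4OAc, acetone/H2O, rt
Reagents that add atoms: water, O
Why: Hydrolysis of the pinacol boronate, driven by periodate cleavage of the liberated diol in a near-neutral acetate buffer, so C2 is not endangered. The free boronic acid is the species that transmetalates to cationic palladium in step 12.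

Step 10
Reactants: 23 2',4',6'-trihydroxyacetophenone
Product: 24 1-[2,4-bis(benzyloxy)-6-hydroxyphenyl]ethan-1-one
Conditions: BnBr (2.05 equiv), K2CO3, DMF, rt
Reagents that add atoms: benzyl bromide, BrCc1ccccc1
Why: Williamson benzylation; two hydroxyls react and the one hydrogen-bonded to the acetyl carbonyl stays, the usual selectivity of this ketone.

Step 11
Reactants: 24 1-[2,4-bis(benzyloxy)-6-hydroxyphenyl]ethan-1-one
Product: 26 5,7-bis(benzyloxy)-4H-chromen-4-one, via enaminone 25 (not isolated)
Conditions: Me2NCH(OMe)2, toluene, 100 °C; then aq. HCl, CH2Cl2, rt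
Reagents that add atoms: N,N-dimethylformamide dimethyl acetal, COC(OC)N(C)C
Why: Condensation of the methyl ketone with the formamide acetal gives enaminone 25; acid-promoted conjugate addition of the ortho hydroxyl and loss of dimethylamine (addition–elimination) closes the pyranone ring.

Step 12
Reactants: 22 (S)-{4-[2-(benzyloxy)-5-(5-(benzyloxy)-7-methoxy-4-oxochroman-2-yl)phenoxy]phenyl}boronic acid; 26 5,7-bis(benzyloxy)-4H-chromen-4-one
Product: 27 (2S)-5-(benzyloxy)-2-{4-(benzyloxy)-3-[4-((2S)-5,7-bis(benzyloxy)-4-oxochroman-2-yl)phenoxy]phenyl}-7-methoxychroman-4-one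
Conditions: 26 (1.5 equiv), Pd(OCOCF3)2 (10 mol%), (R)-t-BuPyOx (12 mol%), NH4PF6 (30 mol%), H2O (5 equiv), ClCH2CH2Cl, 60 °C
Reagents that add atoms: none
Why: Palladium-catalysed asymmetric conjugate addition of an arylboronic acid to a chromone: transmetalation to the cationic divalent palladium pyridine-oxazoline complex, enantio-determining insertion of the C2=C3 bond into the aryl–palladium bond, and protonolysis of the palladium enolate by water. The tert-butyl group of the ligand blocks one face; by the facial model of cyclic enones the (R)-ligand should deliver the aryl group to the Re face of C2 and give the (S)-centre, under catalyst control because C2 of unit 1 is remote. The medium is weakly acidic and free of base, so both flavanone centres should persist.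

Step 13
Reactants: 27 (2S)-5-(benzyloxy)-2-{4-(benzyloxy)-3-[4-((2S)-5,7-bis(benzyloxy)-4-oxochroman-2-yl)phenoxy]phenyl}-7-methoxychroman-4-one
Product: 28 7-O-methyltetrahydroochnaflavone
Conditions: H2 (1 atm), Pd/C, EtOAc/MeOH, rt
Reagents that add atoms: none
Why: Heterogeneous hydrogenolysis of four aryl benzyl ethers in a neutral medium; the methyl ether, the diaryl ether and the ketones are not cleaved at one atmosphere and room temperature. The reaction is stopped at the end of hydrogen uptake to spare the benzylic C2–O1 bonds, and no base is present, so both C2 centres are retained.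

## Compound list

1 | methyl 4-(benzyloxy)-3-hydroxybenzoate | COC(=O)c1ccc(OCc2ccccc2)c(O)c1 | starting material
2 | 4-bromophenylboronic acid | OB(O)c1ccc(Br)cc1 | starting material
3 | methyl 4-(benzyloxy)-3-(4-bromophenoxy)benzoate | COC(=O)c1ccc(OCc2ccccc2)c(Oc2ccc(Br)cc2)c1 | intermediate
4 | N-methoxy-N-methylacetamide | CC(=O)N(C)OC | starting material
5 | lithium 1-[methoxy(methyl)amino]ethen-1-olate | [Li+].C=C([O-])N(C)OC | intermediate
6 | lithium (Z)-1-[4-(benzyloxy)-3-(4-bromophenoxy)phenyl]-3-[methoxy(methyl)amino]-3-oxoprop-1-en-1-olate | [Li+].CON(C)C(=O)/C=C(\[O-])c1ccc(OCc2ccccc2)c(Oc2ccc(Br)cc2)c1 | intermediate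
7 | 3-[4-(benzyloxy)-3-(4-bromophenoxy)phenyl]-N-methoxy-N-methyl-3-oxopropanamide | CON(C)C(=O)CC(=O)c1ccc(OCc2ccccc2)c(Oc2ccc(Br)cc2)c1 | intermediate
8 | (S)-3-[4-(benzyloxy)-3-(4-bromophenoxy)phenyl]-3-hydroxy-N-methoxy-N-methylpropanamide | CON(C)C(=O)C[C@H](O)c1ccc(OCc2ccccc2)c(Oc2ccc(Br)cc2)c1 | intermediate
9 | 5-methoxyresorcinol | COc1cc(O)cc(O)c1 | starting material
10 | 2-iodo-5-methoxybenzene-1,3-diol | COc1cc(O)c(I)c(O)c1 | intermediate
11 | 3-(benzyloxy)-2-iodo-5-methoxyphenol | COc1cc(O)c(I)c(OCc2ccccc2)c1 | intermediate
12 | [3-(benzyloxy)-2-iodo-5-methoxyphenoxy]trimethylsilane | COc1cc(O[Si](C)(C)C)c(I)c(OCc2ccccc2)c1 | intermediate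
13 | {2-(benzyloxy)-4-methoxy-6-[(trimethylsilyl)oxy]phenyl}lithium | [Li]c1c(O[Si](C)(C)C)cc(OC)cc1OCc1ccccc1 | intermediate
14 | lithium 3-(benzyloxy)-5-methoxy-2-(trimethylsilyl)phenolate | [Li+].[O-]c1cc(OC)cc(OCc2ccccc2)c1[Si](C)(C)C | intermediate
15 | 3-(benzyloxy)-5-methoxy-2-(trimethylsilyl)phenyl trifluoromethanesulfonate | COc1cc(OCc2ccccc2)c([Si](C)(C)C)c(OS(=O)(=O)C(F)(F)F)c1 | intermediate
16 | sodium (S)-1-[4-(benzyloxy)-3-(4-bromophenoxy)phenyl]-3-[methoxy(methyl)amino]-3-oxopropan-1-olate | [Na+].CON(C)C(=O)C[C@H]([O-])c1ccc(OCc2ccccc2)c(Oc2ccc(Br)cc2)c1 | intermediate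
17 | 3-(benzyloxy)-5-methoxybenzyne | COC1=CC#CC(OCc2ccccc2)=C1 | intermediate
18 | sodium 2-(benzyloxy)-6-{(S)-1-[4-(benzyloxy)-3-(4-bromophenoxy)phenyl]-3-[methoxy(methyl)amino]-3-oxopropoxy}-4-methoxybenzenide | [Na+].CON(C)C(=O)C[C@H](Oc1cc(OC)cc(OCc2ccccc2)[c-]1)c1ccc(OCc2ccccc2)c(Oc2ccc(Br)cc2)c1 | intermediate
19 | sodium (2S)-5-(benzyloxy)-2-[4-(benzyloxy)-3-(4-bromophenoxy)phenyl]-7-methoxy-4-[methoxy(methyl)amino]chroman-4-olate | [Na+].COc1cc(OCc2ccccc2)c2c(c1)O[C@H](c1ccc(OCc3ccccc3)c(Oc3ccc(Br)cc3)c1)CC2([O-])N(C)OC | intermediate
20 | (S)-5-(benzyloxy)-2-[4-(benzyloxy)-3-(4-bromophenoxy)phenyl]-7-methoxychroman-4-one | COc1cc(OCc2ccccc2)c2c(c1)O[C@H](c1ccc(OCc3ccccc3)c(Oc3ccc(Br)cc3)c1)CC2=O | intermediate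
21 | (S)-5-(benzyloxy)-2-{4-(benzyloxy)-3-[4-(4,4,5,5-tetramethyl-1,3,2-dioxaborolan-2-yl)phenoxy]phenyl}-7-methoxychroman-4-one | COc1cc(OCc2ccccc2)c2c(c1)O[C@H](c1ccc(OCc3ccccc3)c(Oc3ccc(B4OC(C)(C)C(C)(C)O4)cc3)c1)CC2=O | intermediate
22 | (S)-{4-[2-(benzyloxy)-5-(5-(benzyloxy)-7-methoxy-4-oxochroman-2-yl)phenoxy]phenyl}boronic acid | COc1cc(OCc2ccccc2)c2c(c1)O[C@H](c1ccc(OCc3ccccc3)c(Oc3ccc(B(O)O)cc3)c1)CC2=O | intermediate
23 | 2',4',6'-trihydroxyacetophenone | CC(=O)c1c(O)cc(O)cc1O | starting material
24 | 1-[2,4-bis(benzyloxy)-6-hydroxyphenyl]ethan-1-one | CC(=O)c1c(O)cc(OCc2ccccc2)cc1OCc1ccccc1 | intermediate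
25 | (E)-1-[2,4-bis(benzyloxy)-6-hydroxyphenyl]-3-(dimethylamino)prop-2-en-1-one | CN(C)/C=C/C(=O)c1c(O)cc(OCc2ccccc2)cc1OCc1ccccc1 | intermediate
26 | 5,7-bis(benzyloxy)-4H-chromen-4-one | O=c1ccoc2cc(OCc3ccccc3)cc(OCc3ccccc3)c12 | intermediate
27 | (2S)-5-(benzyloxy)-2-{4-(benzyloxy)-3-[4-((2S)-5,7-bis(benzyloxy)-4-oxochroman-2-yl)phenoxy]phenyl}-7-methoxychroman-4-one | COc1cc(OCc2ccccc2)c2c(c1)O[C@H](c1ccc(OCc3ccccc3)c(Oc3ccc([C@@H]4CC(=O)c5c(OCc6ccccc6)cc(OCc6ccccc6)cc5O4)cc3)c1)CC2=O | intermediate
28 | 7-O-methyltetrahydroochnaflavone | COc1cc(O)c2c(c1)O[C@H](c1ccc(O)c(Oc3ccc([C@@H]4CC(=O)c5c(O)cc(O)cc5O4)cc3)c1)CC2=O | target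

## Step count and least certain steps

Total: 13 steps. Longest linear sequence: 8 steps (1, 2, 3, 7, 8, 9, 12, 13; the arm 4, 5, 6 joins at step 7 and is equally long; steps 10 and 11 feed step 12).

Step 7 (key step).
- What may go wrong: proton transfer from C3 to aryl carbanion 18 outruns carbonyl addition, after which the amide enolate ejects the new aryl ether by β-elimination. Configuration may also be lost, either by retro-aldol cleavage of 16 before arylation or by early collapse of 19, which would expose the enolisable flavanone to amide base.
- Why: a Weinreb amide is a modest electrophile, and sodium or caesium holds the tetrahedral adduct less tightly than lithium or magnesium would.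
- Fallback (known chemistry; ring C closed at O1–C2 by intramolecular Mitsunobu etherification): it sets out from 7 and 11 and returns at 20. 7 is reduced as in step 3 but with RuCl[(R,R)-TsDPEN](p-cymene), to give (R)-3-[4-(benzyloxy)-3-(4-bromophenoxy)phenyl]-3-hydroxy-N-methoxy-N-methylpropanamide F1. 11 is treated with n-BuLi (2.1 equiv, THF, −78 °C; O–H deprotonation, then iodine–lithium exchange) to give lithium 3-(benzyloxy)-2-lithio-5-methoxyphenolate F2. F2 is added to F1, whose hydroxyl is first deprotonated with i-PrMgCl, and gives after work-up (R)-1-[2-(benzyloxy)-6-hydroxy-4-methoxyphenyl]-3-[4-(benzyloxy)-3-(4-bromophenoxy)phenyl]-3-hydroxypropan-1-one F3. PPh3 and diisopropyl azodicarboxylate (THF, 0 °C) then activate the benzylic carbinol, and the chelated phenol displaces it with inversion, (R) to (S), to give 20.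

Step 4.
- What may go wrong: iodination at C4 (para to one hydroxyl, ortho to methoxy) or di-iodination, because all three free ring positions of 9 are activated by three oxygens.
- Fallback (directed metalation fixes the site): it sets out from 9 and returns at 10. 9 is converted with MOMCl and i-Pr2NEt (CH2Cl2, 0 °C → rt) into 1-methoxy-3,5-bis(methoxymethoxy)benzene F4. n-BuLi (THF, 0 °C) removes the proton between the two acetal oxygens, where two coordinating groups cooperate, and I2 gives 2-iodo-5-methoxy-1,3-bis(methoxymethoxy)benzene F5. Catalytic HCl in MeOH at rt removes both acetals and gives 10.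

Step 8.
- What may go wrong: partial loss of configuration at C2 through acetate-promoted enolisation at C3 and reversible ring opening during the hours at 80 °C.
- Fallback (the enolisable ketone is removed for the duration of the basic step): it sets out from 20 and returns at 21. NaBH4 (MeOH/THF, 0 °C) gives (2S)-5-(benzyloxy)-2-[4-(benzyloxy)-3-(4-bromophenoxy)phenyl]-7-methoxychroman-4-ol F6; either C4 epimer serves. Borylation under the conditions of step 8 gives (2S)-5-(benzyloxy)-2-{4-(benzyloxy)-3-[4-(4,4,5,5-tetramethyl-1,3,2-dioxaborolan-2-yl)phenoxy]phenyl}-7-methoxychroman-4-ol F7. Dess–Martin periodinane (CH2Cl2, rt) re-oxidises C4 and gives 21.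

Step 12.
- What may go wrong: slow insertion of the electron-rich chromone, whose two alkoxy donors are conjugated with the enone, so that protodeboronation of 22 competes. Facial control may also be incomplete or of the opposite sense, which would give a C2 epimer of unit 2 that is hard to separate.
- Fallback (traceless activation of the acceptor): it sets out from 24 and returns at 28. 24 is C-acylated with dibenzyl carbonate (NaH, toluene, 80 °C) to benzyl 3-[2,4-bis(benzyloxy)-6-hydroxyphenyl]-3-oxopropanoate F8. Me2NCH(OMe)2 (toluene, 80 °C) closes it to benzyl 5,7-bis(benzyloxy)-4-oxo-4H-chromene-3-carboxylate F9, an alkylidene β-keto ester far more electrophilic at C2 than 26. 22 is added to F9 with the catalyst system of step 12 at lower temperature and gives benzyl (2S)-5,7-bis(benzyloxy)-2-{4-[2-(benzyloxy)-5-((S)-5-(benzyloxy)-7-methoxy-4-oxochroman-2-yl)phenoxy]phenyl}-4-oxochromane-3-carboxylate F10 (C3 epimers; that centre is lost later). Hydrogenolysis as in step 13 removes the five benzyl groups, and the β-keto acid loses CO2 on gentle warming to give 28 directly.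

## Further compounds

F1 | step 7 | (R)-3-[4-(benzyloxy)-3-(4-bromophenoxy)phenyl]-3-hydroxy-N-methoxy-N-methylpropanamide | CON(C)C(=O)C[C@@H](O)c1ccc(OCc2ccccc2)c(Oc2ccc(Br)cc2)c1
F2 | step 7 | lithium 3-(benzyloxy)-2-lithio-5-methoxyphenolate | [Li]Oc1cc(OC)cc(OCc2ccccc2)c1[Li]
F3 | step 7 | (R)-1-[2-(benzyloxy)-6-hydroxy-4-methoxyphenyl]-3-[4-(benzyloxy)-3-(4-bromophenoxy)phenyl]-3-hydroxypropan-1-one | COc1cc(O)c(C(=O)C[C@@H](O)c2ccc(OCc3ccccc3)c(Oc3ccc(Br)cc3)c2)c(OCc2ccccc2)c1
F4 | step 4 | 1-methoxy-3,5-bis(methoxymethoxy)benzene | COCOc1cc(OC)cc(OCOC)c1
F5 | step 4 | 2-iodo-5-methoxy-1,3-bis(methoxymethoxy)benzene | COCOc1cc(OC)cc(OCOC)c1I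
F6 | step 8 | (2S)-5-(benzyloxy)-2-[4-(benzyloxy)-3-(4-bromophenoxy)phenyl]-7-methoxychroman-4-ol | COc1cc(OCc2ccccc2)c2c(c1)O[C@H](c1ccc(OCc3ccccc3)c(Oc3ccc(Br)cc3)c1)CC2O
F7 | step 8 | (2S)-5-(benzyloxy)-2-{4-(benzyloxy)-3-[4-(4,4,5,5-tetramethyl-1,3,2-dioxaborolan-2-yl)phenoxy]phenyl}-7-methoxychroman-4-ol | COc1cc(OCc2ccccc2)c2c(c1)O[C@H](c1ccc(OCc3ccccc3)c(Oc3ccc(B4OC(C)(C)C(C)(C)O4)cc3)c1)CC2O
F8 | step 12 | benzyl 3-[2,4-bis(benzyloxy)-6-hydroxyphenyl]-3-oxopropanoate | O=C(CC(=O)c1c(O)cc(OCc2ccccc2)cc1OCc1ccccc1)OCc1ccccc1
F9 | step 12 | benzyl 5,7-bis(benzyloxy)-4-oxo-4H-chromene-3-carboxylate | O=C(OCc1ccccc1)c1coc2cc(OCc3ccccc3)cc(OCc3ccccc3)c2c1=O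
F10 | step 12 | benzyl (2S)-5,7-bis(benzyloxy)-2-{4-[2-(benzyloxy)-5-((S)-5-(benzyloxy)-7-methoxy-4-oxochroman-2-yl)phenoxy]phenyl}-4-oxochromane-3-carboxylate | COc1cc(OCc2ccccc2)c2c(c1)O[C@H](c1ccc(OCc3ccccc3)c(Oc3ccc([C@@H]4C(C(=O)OCc5ccccc5)C(=O)c5c(OCc6ccccc6)cc(OCc6ccccc6)cc5O4)cc3)c1)CC2=O
A1 | alternative 1 | (2S)-5-(benzyloxy)-2-{4-(benzyloxy)-3-[4-((2S)-5,7-bis(benzyloxy)-4-oxochroman-2-yl)phenoxy]phenyl}-7-methoxychroman-4-one | COc1cc(OCc2ccccc2)c2c(c1)O[C@H](c1ccc(OCc3ccccc3)c(Oc3ccc([C@@H]4CC(=O)c5c(OCc6ccccc6)cc(OCc6ccccc6)cc5O4)cc3)c1)CC2=O
A2 | alternative 1 | (S)-1-[2-(benzyloxy)-6-fluoro-4-methoxyphenyl]-3-{4-(benzyloxy)-3-[4-((S)-3-[2,4-bis(benzyloxy)-6-fluorophenyl]-1-hydroxy-3-oxopropyl)phenoxy]phenyl}-3-hydroxypropan-1-one | COc1cc(F)c(C(=O)C[C@H](O)c2ccc(OCc3ccccc3)c(Oc3ccc([C@@H](O)CC(=O)c4c(F)cc(OCc5ccccc5)cc4OCc4ccccc4)cc3)c2)c(OCc2ccccc2)c1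
A3 | alternative 2 | (S)-5,7-bis(benzyloxy)-2-{4-[2-(benzyloxy)-5-chlorophenoxy]phenyl}chroman-4-one | Clc1ccc(OCc2ccccc2)c(Oc2ccc([C@@H]3CC(=O)c4c(OCc5ccccc5)cc(OCc5ccccc5)cc4O3)cc2)c1
A4 | alternative 2 | (S)-5,7-bis(benzyloxy)-2-ethynylchroman-4-one | C#C[C@@H]1CC(=O)c2c(OCc3ccccc3)cc(OCc3ccccc3)cc2O1
A5 | alternative 2 | 2-[2-(benzyloxy)-5-chlorophenoxy]buta-1,3-diene | C=CC(=C)Oc1cc(Cl)ccc1OCc1ccccc1
A6 | alternative 2 | (S)-5,7-bis(benzyloxy)-2-{4-[2-(benzyloxy)-5-chlorophenoxy]cyclohexa-1,4-dien-1-yl}chroman-4-one | Clc1ccc(OCc2ccccc2)c(OC2=CCC([C@@H]3CC(=O)c4c(OCc5ccccc5)cc(OCc5ccccc5)cc4O3)=CC2)c1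
A7 | alternative 3 | (S)-2-[4-(benzyloxy)-3-(4-bromophenoxy)phenyl]-5-hydroxy-7-methoxychroman-4-one | COc1cc(O)c2c(c1)O[C@H](c1ccc(OCc3ccccc3)c(Oc3ccc(Br)cc3)c1)CC2=O
A8 | alternative 3 | (S)-2-[4-(benzyloxy)-3-(4-bromophenoxy)phenyl]-6-(2-diazoacetyl)-2,3-dihydro-4H-pyran-4-one | [N-]=[N+]=CC(=O)C1=CC(=O)C[C@@H](c2ccc(OCc3ccccc3)c(Oc3ccc(Br)cc3)c2)O1
A9 | alternative 3 | methoxyethyne | COC#C
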